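At early times target rises from zero in a flask charged with substrate, so at the first instant it comes from the direct step, substrate to target, and the steps with target on their left run at zero rate.

the same everywhere: substrate 0.020 M; time 30 s

| run | temperature | remark |
|---|---|---|
| eta | 110 °C |  |
| beta | 140 °C |  |
| theta | 80 °C |  |
| delta |  | at 140 °C until 20 s, from then on at 80 °C |

- the flask with the highest amount of target, in percent of the substrate charged ("all alike" if they lie within 1.5 percentage points) (eta / beta / theta / delta / all alike)
- final target, as a percentage of the substrate charged, in eta
- final target, as a percentage of the substrate charged, in beta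
- final target, as a percentage of the substrate charged, in theta
- final target, as a percentage of the substrate charged, in delta

- percentages count the substrate that a species holds: one side product counts as two
- where a step has two of a species, its rate is k times that concentration squared, and two are used at each turn
- constants are those at 80 °C; use the activation energies and enthalpies for any other temperature

    substrate + target → side product (k1 = 0.11 L mol⁻¹ s⁻¹, Ea1 = 56.0 kJ mol⁻¹)
    substrate → target (k2 = 7.8 × 10⁻⁵ s⁻¹, Ea2 = 118 kJ mol⁻¹)
    substrate ⇌ dormant form (K3 = 2.8, k3 = 0.021 s⁻¹, Ea3 = 93.0 kJ mol⁻¹, ΔH3 = −18.0 kJ mol⁻¹)
    substrate + 2 target → 3 target (k4 = 200 L² mol⁻² s⁻¹, Ea4 = 37.0 kJ mol⁻¹)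
    (constants at 80 °C)

How much target the direct step makes depends on the substrate it has to work on. In theta, at 80 °C, substrate also parks reversibly as the dormant form, with a relaxation half-life of 24.3 s (both ways together). That is shorter than the 30 s of the run, so the substrate curve bends within the run. The equilibrium lies at 0.00526 M of free substrate, approached exponentially at 0.0285 s⁻¹, forward and back together. Integrating that curve gave me 0.0152 M: this is the mean free substrate, the substrate concentration averaged over the run. My rule, while target stays small, is that target equals the direct rate constant, 7.8 × 10⁻⁵ s⁻¹, times mean free substrate times time.

| theta | free substrate | target made per second |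
|---|---|---|
| start | 0.020 M | 1.56 × 10⁻⁶ M s⁻¹ |
| mid-run | 0.0149 M | 1.16 × 10⁻⁶ M s⁻¹ |
| end | 0.0115 M | 8.99 × 10⁻⁷ M s⁻¹ |

Reading down, substrate drops 0.00510 M by mid-run and then 0.00340 M, less, so the curve sags. Reading the ends against each other, their average is 0.0158 M, 3.93% above the integrated mean, so I kept the integrated value.

The rule gives 3.55 × 10⁻⁵ M of target, or 0.177% of the charge in theta. At that amount in theta the side step takes 5.01% of what the direct step makes, and autocatalysis adds 0.323%, so I kept the rule for theta.

In beta it does not. The direct step is 340 times faster in beta than in theta and the equilibrium constant is 1.15, so with free substrate at its equilibrium share the rule offers 37.3%. At that amount in beta, though, autocatalysis runs 2.60 times the direct rate. My reckoning stopped there.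

The forecast named beta highest, with 2.17% in eta, 44% in beta, 0.175% in theta and 27% in delta. Of beta it said: “the rise is autocatalytic”. My theta figure lies slightly above its own.

The flasks gave beta highest, with 2.16% in eta, 44.3% in beta, 0.173% in theta and 26.9% in delta, each inside the forecast's range. Theta ended holding 0.00872% as side product, which counts double, so 0.00436% of the charge was target taken away. The mean free substrate gave 0.177% in theta, which stands 0.0044 percentage points above the result for theta.

Theta read at 50 s has a mean free substrate of 0.0131 M, lower than over the 30 s run, and the rule gives 0.256%. The flask gave 0.247%.

Its constants were drawn at random within sensible limits, and the outcome is calculated.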